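A small charge of reagent goes into larch, the flask asked about: 1.05 M against 1.0 M of solid substrate, none of it in solution at the start. An earlier flask, maple, ran the same charges colder.

| setting | larch | maple | flask |
|---|---|---|---|
| solid substrate | 1 M | 1 M | 1.0 M |
| reagent | 1.05 M | 1.05 M | 1.05 M |
| temperature | −20 °C | −35 °C | −20 °C |
| remark | the very flask that is asked about, followed so far | run made earlier |  |
| time |  |  | 1.5 h |

| run | time / min | target / % |
|---|---|---|
| larch | 12.0 | 11.2 |
| larch | 25.0 | 15.1 |
| larch | 40.0 | 12.4 |
| larch | 50.0 | 11.8 |
| larch | 60.0 | 12.3 |
| larch | 80.0 | 13.1 |
| maple | 25.0 | 42.4 |
| maple | 50.0 | 41.5 |
| maple | 80.0 | 40.6 |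
| maple | 120 | 41.3 |
| maple | 180 | 41.7 |

(readings scatter by 1 percentage point)

- amounts and yields of target count solid product too
- given per volume of solution although it is solid: solid substrate, solid product
- the volume of additions can be left aside
- what may be going on: dissolved substrate + reagent -> target; solid substrate <-> dissolved substrate; solid product <-> target; reagent -> side product
- at the start none of the solid substrate is in solution

* target, in percent of the solid substrate first charged, at 1.5 h
* the remedy with the largest gain of target, or "none" below 2 percentage points (midnight / summer / winter / none)
* target present, in percent of the solid substrate first charged, after midnight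
* target present, in percent of the solid substrate first charged, after winter

- midnight: change nothing and wait 25 min more
- summer: at 1.5 h add reagent, 50.0% of the amount charged, then wait 25 min
- winter: at 1.5 h raise the temperature by 15 K, then wait 25 min

Two colleagues stand before these readings. Both see a flat line: larch averages 12.7% and maple 41.5%.

The first calls the line a ceiling: target stands at a limit of position, a solubility or an equilibrium, so fresh reagent adds nothing to larch. The second calls it a race: reagent goes to side product while it makes target, and the line marks where the reagent ended.

Her quantity is a ratio. In larch, target on the line over reagent charged is 0.120; call this the reagent share, target made per reagent charged, a kind of selectivity. In maple it is 0.395, higher than in larch, which suits a loss that steepens with warmth. He answers that an equilibrium may also lie further over in the cold.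

They part on summer, and I side with the race. Larch already reads 11.2% at 12.0 min, so I take the loss of reagent as the fast step and reckon it over well before 1.5 h. On that estimate, waiting and warming gain nothing, and larch stays on its line.

Added reagent, 50.0% of the charge, at the same share gives 6.3 percentage points, above the margin of 2 points. I hold that as a low estimate: the first charge met a solution that started empty, while the added reagent meets one that has stood for 1.5 h.

The forecast reads 12.7% now, 12.7% after midnight, 12.7% after winter, and summer as best, on the grounds: “Waiting does nothing, and warming does nothing because no reagent remains.”

Larch gives 12.7% at 1.5 h, 12.7% after midnight and 12.7% after winter, with 0% of its reagent left at 90.0 min. The best remedy is summer, gaining 35 points, more than midnight or winter and well above my low estimate.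

    dissolved substrate + reagent → target (k = 0.150 L mol⁻¹ s⁻¹, Ea = 52.0 kJ mol⁻¹)
    solid substrate ⇌ dissolved substrate, rate k2*(cs2 - [dissolved substrate]) while solid is left; crystals form when [dissolved substrate] > cs2 (solubility = 0.530 M, k = 0.00350 s⁻¹)
    solid product ⇌ target, rate k3*(cs3 - [target]) while solid is left; crystals form when [target] > cs3 (solubility = 13.0 mM, k = 0.112 s⁻¹)
    reagent → side product (k = 0.0243 s⁻¹, Ea = 62.0 kJ mol⁻¹)
    (constants at −20 °C)

The ceiling view holds for dissolved substrate: larch shows 53.0% at 45.0 min and 53.0% at 900 min, with 34.3% still solid beside it. For a neighbour charged at the start with 2.6 M of reagent, the larch share gives 31.2% target. That neighbour holds 19.2% at 90.0 min, less than the share gives, with 0% of its reagent left and 2.41 M of side product.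

All runs were generated by integration with constants of no real substance; scatter was added.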